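## The problem

Isoamoritin (20) is a (2S)-flavanone: a chroman-4-one in which ring A is fused to the pyranone ring C and ring B is attached at C2. C2, the only stereocentre, is benzylic, carries the ring oxygen and lies β to the C4 ketone, so nothing else in the molecule can direct it, and it can be lost by retro-oxa-Michael opening to the 2'-hydroxychalcone (easily under base, more slowly on long heating or in acid). Ring A is fully substituted (5-OH, 7-OH, prenyl at C6 and C8) and ring B carries 3'-OH, 4'-OMe and a 5'-prenyl group. Three trisubstituted alkenes therefore have to be placed on electron-rich rings without O- versus C-alkylation mixtures and without reverse (1,1-dimethylallyl) isomers. The prenyl groups do not survive strong acid (cyclisation onto an ortho hydroxyl to a 2,2-dimethylchroman, addition of HX) or peracids, and the free phenols together with C2 rule out a strongly basic end-game. The feature that opens the way is the pattern of ring A: C6 and C8 are its only two CH carbons; C6 is ortho to both O5 and O7, and C8 is ortho to O7 and para to O5. An allyl group parked on O5 or O7 can therefore reach only C6 or C8 by [3,3] shifts, whatever the order of events. Ring B repeats this logic on a small scale: its side chain sits ortho to the oxygen that ends as the methyl ether, so it too can be delivered from oxygen.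

## Retrosynthesis

In what follows "allyl" is prop-2-en-1-yl, "prenyl" is 3-methylbut-2-en-1-yl and MOM is methoxymethyl.

**Prenyl groups (20 ⇒ 18 + 19).** The three CH=CMe2 double bonds are cut, leading back to the triallyl triphenol 18 and three equivalents of 2-methyl-2-butene (19). Direct C-prenylation of a phloroglucinol-type ring gives O/C and mono/di mixtures, and a Claisen shift of a prenyl ether delivers the reverse-prenyl group to the ortho carbon. An allyl group is a prenyl surrogate that tolerates heat and acid and gives the same chain whether it arrives ortho or para. One neutral cross-metathesis then makes all three prenyl groups at the very end. The forward step must exchange three terminal alkenes in the presence of free phenols.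

**3'-Hydroxyl (18 ⇒ 17).** The O–CH2 bond of a MOM ether is cut. This acid step is placed before the metathesis so that acid meets only allyl groups, never an ortho-prenylphenol. The precursor 17 differs from 18 only by the acetal, and the forward step needs dilute acid that does not open ring C.

**Ring A side chains (17 ⇒ 15, the key disconnection).** The C6–CH2 and C8–CH2 bonds are cut and both allyl groups are returned to O5 and O7, giving the (2S)-5,7-bis(allyloxy)flavanone 15. The neighbouring options are worse: direct C-allylation of ring A at the diol stage needs base, which racemises C2 and gives O/C mixtures, and building ring A with its chains in place costs many steps. Precursor 15 has a plain resorcinol-type ring A that traces back to 2,4,6-trihydroxyacetophenone (11). The forward reaction must drive two sigmatropic shifts to completion without base and without loss of C2.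

**C2–aryl bond (15 ⇒ 14 + 10).** The C2–C1' bond is cut, giving the achiral chromone 14 and the arylboronic acid 10. A catalytic asymmetric 1,4-addition sets C2 while the two halves are joined. The alternative, closing the O1–C2 bond by asymmetric oxa-Michael addition, is less reliable when the enone is not further activated. The catalyst must control the face of C2, tolerate three allyl groups and avoid ring opening of the enolate.

**Chromone (14 ⇒ 12 ⇒ 11 + 2).** C2 of the chromone is a one-carbon unit condensed onto the acetyl group of 12. The two allyl ether C–O bonds lead back to 11 and two equivalents of allyl bromide (2). The hydroxyl that stays hydrogen-bonded to the ketone is left free and becomes O1.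

**Boronic acid (10 ⇒ 8).** The C–B bond is cut to the aryl bromide 8. The bromine sits para to the future methoxy group and marks C1'. Bromide 8 is a stable benzene derivative, and the forward step needs halogen–metal exchange that is faster than any deprotonation.

**Ring B pattern (8 ⇒ 7 ⇒ 6 ⇒ 5 ⇒ 3 ⇒ 1 + 2).** Methylation (8 ⇒ 7) follows a ring B Claisen shift (7 ⇒ 6) that moves the allyl group from the oxygen that becomes the 4'-methoxy group to its only free ortho carbon. The MOM ether 6 comes from phenol 5, and the phenol from the aldehyde 3 by Baeyer–Villiger oxidation, so the formyl group of 5-bromosalicylaldehyde (1) ends as the 3'-oxygen. The oxidation is placed at the allyl ether stage, where the alkene is least nucleophilic towards peracid.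

## Roads not taken

**Alternative 1:** Ring A is built, not decorated. The cut runs through C8a–C4a and C5–C6: 3-tert-butoxy-2,4-diprenylcyclobutenone A2 is heated with siloxyalkyne A3, which already carries the C4–C3–C2 chain and ring B.

- Forward key step: electrocyclic opening of A2, [2+2] addition to the alkyne of A3, a second opening and 6π closure (Danheiser-type benzannulation) give the pentasubstituted phenol A1.
- Merits: every substituent of ring A is placed by construction, the prenyl groups arrive intact, and no flavanone is ever heated.
- Weak points: A2 and A3 each need a multistep synthesis. Once A2 has opened, its ketene has a prenyl alkene within reach for an intramolecular [2+2] addition. After A1 the route still needs sorting of four silyl ethers, oxidation at C4, closure of ring C at C2 by Mitsunobu inversion at an electron-rich benzylic carbinol (ionisation would erode the configuration), and acid cleavage of a tert-butyl ether flanked by two prenyl groups.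
- Comparison: this road is better in that ring A regiochemistry never depends on a migration and C2 is never exposed to high temperature as a flavanone. The chosen plan sets against it twelve steps from four commodity chemicals and a regiochemistry that is just as unambiguous, because ring A has only two open carbons.

**Alternative 2:** Ring C is closed by cycloaddition. O1–C2 and C3–C4 are cut: a chiral Brønsted acid ionises the ring A salicylaldehyde dimethyl acetal A5 with loss of methanol, and the ring B styrene A6 adds across the oxa-diene unit so exposed in a hetero-[4+2] reaction to give the 2,4-cis-4-methoxyflavan A4.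

- Merits: convergent; two bonds, ring C and C2 are formed in one catalytic step; both halves bring their prenyl groups, so there is no late metathesis and no high temperature.
- Weak points: A4 is at the flavan oxidation level. The C4 methyl ether must be solvolysed and the alcohol oxidised in the presence of three prenyl groups, and ionisation at C4 can reopen ring C. The acid catalyst meets three MOM acetals and three trisubstituted alkenes. The ionised form of A5, on a fully substituted and strongly donating ring, is stabilised and slow to react, and the prenyl alkenes compete as 2π partners. The ring A diprenylation problem is not solved but moved into the synthesis of A5.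
- Comparison: this road is more convergent and milder. The chosen plan sets against it an asymmetric step on a substrate class with direct precedent, a product already at the ketone oxidation level, and an actual solution to the ring A substitution.

**Alternative 3:** C2–C3 is cut. The aryl diazomethyl ketone A8, whose O1 already carries the ring B benzyl group, is decomposed by a chiral dirhodium tetracarboxylate. The rhodium carbenoid from A8 inserts into the benzylic C–H bond next to oxygen, forming C2–C3, closing ring C and setting C2, to give isoamoritin tris(triisopropylsilyl) ether A7.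

- Merits: the best end-game of all four, since A7 is one buffered desilylation from the target. The stereocentre forms in the ring-closing step under neutral, cold conditions.
- Weak points: the ortho ether oxygen can intercept the carbenoid, after which a Stevens [1,2] benzyl shift closes a five-membered ring in place of ring C. Insertion to a six-membered ring is less favoured than this ylide pathway. Acceptor-only carbenoids give modest enantiocontrol with carboxylate catalysts. The prenyl alkenes are cyclopropanation sites. A8 needs a hexasubstituted benzoic acid, its benzyl ether and diazomethane.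
- Comparison: this road has a shorter finish and handles no flavanone at high temperature. The chosen plan sets against it firm precedent for every bond-forming step and no chemoselectivity contest at the key stage.

Key step: step 10

Remark on the chemistry: the (S)-series biaryl diphosphine is assumed to deliver the aryl group to the face of C2 that gives the (2S)-flavanone, by analogy with the known sense for cyclic enones; if the first run shows the opposite sense, the (R)-ligand is used and nothing else changes. Flavanone numbering is used throughout, with primed positions on ring B.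

## Route

Step 1
Reactants: 1 5-bromosalicylaldehyde; 2 allyl bromide
Product: 3 2-(allyloxy)-5-bromobenzaldehyde
Conditions: K2CO3, DMF, 25 °C
Reagents that add atoms: none
Why: Williamson etherification of the phenoxide with a primary allylic bromide (SN2); the aldehyde is untouched by K2CO3 at room temperature.

Step 2
Reactants: 3 2-(allyloxy)-5-bromobenzaldehyde
Product: 5 2-(allyloxy)-5-bromophenol, via 2-(allyloxy)-5-bromophenyl formate 4 (not isolated)
Conditions: mCPBA, CH2Cl2, 0 to 25 °C; then K2CO3, MeOH, 25 °C
Reagents that add atoms: 3-chloroperoxybenzoic acid (mCPBA), O=C(OO)c1cccc(Cl)c1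
Why: Baeyer–Villiger oxidation in which the ortho-alkoxyaryl group migrates in preference to hydrogen to give formate 4, which methanol cleaves by transesterification. The alkene of an allyl aryl ether is monosubstituted and inductively deactivated, so epoxidation should be much slower than oxidation of the aldehyde; this is why the oxidation precedes any C-allyl group.

Step 3
Reactants: 5 2-(allyloxy)-5-bromophenol
Product: 6 1-(allyloxy)-4-bromo-2-(methoxymethoxy)benzene
Conditions: MOMCl, iPr2NEt, CH2Cl2, 0 to 25 °C
Reagents that add atoms: chloromethyl methyl ether (MOMCl), COCCl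
Why: O-alkylation of the phenol with an α-chloro ether under amine base; the MOM ether should withstand the organolithium, the rhodium step and the heating that follow.

Step 4
Reactants: 6 1-(allyloxy)-4-bromo-2-(methoxymethoxy)benzene
Product: 7 2-allyl-4-bromo-6-(methoxymethoxy)phenol
Conditions: N,N-diethylaniline, 190 °C, N2
Reagents that add atoms: none
Why: Aromatic Claisen rearrangement ([3,3] shift, then enolisation): one ortho carbon carries the MOM ether and the para carbon carries bromine, so the allyl group can only settle on the single free ortho carbon, next to the oxygen that becomes the 4'-methoxy group. The weakly basic solvent keeps adventitious acid away from the acetal.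

Step 5
Reactants: 7 2-allyl-4-bromo-6-(methoxymethoxy)phenol
Product: 8 1-allyl-5-bromo-2-methoxy-3-(methoxymethoxy)benzene
Conditions: MeI, K2CO3, DMF, 25 to 40 °C
Reagents that add atoms: iodomethane, CI
Why: Williamson O-methylation of the flanked phenol with a small electrophile; there is no competing nucleophilic site.

Step 6
Reactants: 8 1-allyl-5-bromo-2-methoxy-3-(methoxymethoxy)benzene
Product: 10 [3-allyl-4-methoxy-5-(methoxymethoxy)phenyl]boronic acid, via aryllithium 9 (not isolated)
Conditions: n-BuLi, THF, −78 °C; B(OiPr)3, −78 to 0 °C; aq. NH4Cl
Reagents that add atoms: triisopropyl borate, CC(C)OB(OC(C)C)OC(C)C; water, O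
Why: Bromine–lithium exchange at −78 °C is faster than deprotonation next to the allyl group or ortho to the MOM ether; aryllithium 9 is trapped by the borate, and hydrolysis near pH 5 should give the boronic acid with the acetal intact.

Step 7
Reactants: 11 2,4,6-trihydroxyacetophenone; 2 allyl bromide
Product: 12 1-[2-hydroxy-4,6-bis(allyloxy)phenyl]ethan-1-one
Conditions: K2CO3 (2.2 equiv), allyl bromide (2.2 equiv), acetone, reflux
Reagents that add atoms: allyl bromide (the second equivalent of 2), C=CCBr
Why: Twofold Williamson etherification that consumes two equivalents of 2, one for the para hydroxyl and one for either of the two equivalent ortho hydroxyls. The last hydroxyl is then held in a hydrogen bond to the carbonyl and should not react under these mild conditions.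

Step 8
Reactants: 12 1-[2-hydroxy-4,6-bis(allyloxy)phenyl]ethan-1-one
Product: 14 5,7-bis(allyloxy)-4H-chromen-4-one, via enaminone 13 (not isolated)
Conditions: Me2NCH(OMe)2, toluene, 90 °C; then conc. HCl, CH2Cl2, 25 to 40 °C
Reagents that add atoms: N,N-dimethylformamide dimethyl acetal, COC(OC)N(C)C
Why: Condensation of the methyl ketone with the amide acetal gives enaminone 13; acid then promotes conjugate addition of the ortho hydroxyl and loss of dimethylamine (addition–elimination) to close the chromone. 90 °C is far below the Claisen threshold of the allyl ethers.

Step 9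
Reactants: 14 5,7-bis(allyloxy)-4H-chromen-4-one; 10 [3-allyl-4-methoxy-5-(methoxymethoxy)phenyl]boronic acid
Product: 15 (2S)-5,7-bis(allyloxy)-2-[3-allyl-4-methoxy-5-(methoxymethoxy)phenyl]chroman-4-one
Conditions: [Rh(OH)(cod)]2 (2.5 mol %), (S)-MeO-F12-BIPHEP (5.5 mol %), 10 (2 equiv), toluene/H2O, 25 °C
Reagents that add atoms: none
Why: Hayashi–Miyaura asymmetric 1,4-addition: aryl transfer from boron to monovalent rhodium, enantioface-selective insertion of the C2=C3 bond, and protonolysis of the rhodium enolate by water. The C2-symmetric biaryl diphosphine (3,4,5-trifluorophenyl groups on phosphorus) shields one face of the bound chromone and so sets C2 as S under catalyst control; its electron-poor phosphorus speeds transmetalation, so the reaction should run at room temperature without added base, where the enolate does not open to a chalcone.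

Step 10
Reactants: 15 (2S)-5,7-bis(allyloxy)-2-[3-allyl-4-methoxy-5-(methoxymethoxy)phenyl]chroman-4-one
Product: 17 (2S)-6,8-diallyl-5,7-dihydroxy-2-[3-allyl-4-methoxy-5-(methoxymethoxy)phenyl]chroman-4-one, via 6-allyl-7-allyloxy-5-hydroxyflavanone 16 (not isolated)
Conditions: Eu(fod)3 (10 mol %), degassed 1,2-dichlorobenzene, 80 °C, then 180 °C, sealed tube, silanised glass, Ar
Reagents that add atoms: none
Why: Each allyl aryl ether undergoes a concerted suprafacial [3,3] sigmatropic shift (aromatic Claisen rearrangement) through a chair-like transition state to an ortho-cyclohexadienone that enolises to the phenol. Eu(fod)3 chelated between the C4 carbonyl and O5 polarises the O5–allyl bond, so this ether should shift first, below 100 °C, to C6, its only free ortho carbon, giving 16 with its new 5-OH hydrogen-bonded to C4=O. The O7 ether then shifts thermally to C8, the one ortho carbon still open; a shift onto the occupied C6 gives a blocked dienone that can only revert or pass the allyl group on by a Cope [3,3] shift (para-Claisen–Cope), so every order of events drains to the 6,8-diallyl-5,7-diol 17. The closest known reactions are the thermal and Eu(fod)3-promoted Claisen and Claisen–Cope rearrangements of 5-O- and 7-O-allyl and prenyl flavonoids. No ring is closed and no stereocentre is created; C2 is a spectator. The only selectivity needed is regiochemical, and it is secured by the substrate itself, because C6 and C8 are the only unsubstituted carbons of ring A and each is ortho or para to both ether oxygens. Unsubstituted allyl groups are used so that ortho and para delivery give the same chain, with no reverse-prenyl isomers. The medium is aprotic and base-free so that the flavanone does not open to the 2'-hydroxychalcone and lose C2; the ring B allyl group and the MOM ether should be inert.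

Step 11
Reactants: 17 (2S)-6,8-diallyl-5,7-dihydroxy-2-[3-allyl-4-methoxy-5-(methoxymethoxy)phenyl]chroman-4-one
Product: 18 (2S)-6,8-diallyl-2-(3-allyl-5-hydroxy-4-methoxyphenyl)-5,7-dihydroxychroman-4-one
Conditions: HCl (3 M aq)/MeOH, 40 °C
Reagents that add atoms: none
Why: Acid-catalysed acetal exchange; the MOM group leaves as dimethoxymethane. No prenyl group is present yet and monosubstituted allyl groups are not protonated by dilute acid, so neither chroman formation nor methanol addition is expected, and a 5-hydroxyflavanone should hold C2 under these conditions.

Step 12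
Reactants: 18 (2S)-6,8-diallyl-2-(3-allyl-5-hydroxy-4-methoxyphenyl)-5,7-dihydroxychroman-4-one; 19 2-methyl-2-butene
Product: 20 isoamoritin
Conditions: second-generation Grubbs catalyst, RuCl2(=CHPh)(H2IMes)(PCy3) (10 mol %), 2-methyl-2-butene (large excess)/CH2Cl2, 40 °C, sealed tube
Reagents that add atoms: 2-methyl-2-butene (the two further equivalents of 19), CC=C(C)C
Why: Threefold olefin cross-metathesis in which each terminal alkene takes one isopropylidene unit from a molecule of 19, used in large excess, and releases propene. The trisubstituted product alkenes do not re-enter the cycle productively, and the conditions are neutral, so C2 and the free phenols should be left alone.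

## Compound list

1 | 5-bromosalicylaldehyde | O=Cc1cc(Br)ccc1O | starting material
2 | allyl bromide | C=CCBr | starting material
3 | 2-(allyloxy)-5-bromobenzaldehyde | C=CCOc1ccc(Br)cc1C=O | intermediate
4 | 2-(allyloxy)-5-bromophenyl formate | C=CCOc1ccc(Br)cc1OC=O | intermediate
5 | 2-(allyloxy)-5-bromophenol | C=CCOc1ccc(Br)cc1O | intermediate
6 | 1-(allyloxy)-4-bromo-2-(methoxymethoxy)benzene | C=CCOc1ccc(Br)cc1OCOC | intermediate
7 | 2-allyl-4-bromo-6-(methoxymethoxy)phenol | COCOc1cc(Br)cc(CC=C)c1O | intermediate
8 | 1-allyl-5-bromo-2-methoxy-3-(methoxymethoxy)benzene | COCOc1cc(Br)cc(CC=C)c1OC | intermediate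
9 | [3-allyl-4-methoxy-5-(methoxymethoxy)phenyl]lithium | [Li]c1cc(CC=C)c(OC)c(OCOC)c1 | intermediate
10 | [3-allyl-4-methoxy-5-(methoxymethoxy)phenyl]boronic acid | COCOc1cc(B(O)O)cc(CC=C)c1OC | intermediate
11 | 2,4,6-trihydroxyacetophenone | CC(=O)c1c(O)cc(O)cc1O | starting material
12 | 1-[2-hydroxy-4,6-bis(allyloxy)phenyl]ethan-1-one | CC(=O)c1c(O)cc(OCC=C)cc1OCC=C | intermediate
13 | (E)-3-(dimethylamino)-1-[2-hydroxy-4,6-bis(allyloxy)phenyl]prop-2-en-1-one | CN(C)/C=C/C(=O)c1c(O)cc(OCC=C)cc1OCC=C | intermediate
14 | 5,7-bis(allyloxy)-4H-chromen-4-one | O=c1ccoc2cc(OCC=C)cc(OCC=C)c12 | intermediate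
15 | (2S)-5,7-bis(allyloxy)-2-[3-allyl-4-methoxy-5-(methoxymethoxy)phenyl]chroman-4-one | COc1c(OCOC)cc([C@@H]2CC(=O)c3c(OCC=C)cc(OCC=C)cc3O2)cc1CC=C | intermediate
16 | (2S)-6-allyl-7-(allyloxy)-5-hydroxy-2-[3-allyl-4-methoxy-5-(methoxymethoxy)phenyl]chroman-4-one | COc1c(OCOC)cc([C@@H]2CC(=O)c3c(O)c(CC=C)c(OCC=C)cc3O2)cc1CC=C | intermediate
17 | (2S)-6,8-diallyl-5,7-dihydroxy-2-[3-allyl-4-methoxy-5-(methoxymethoxy)phenyl]chroman-4-one | COc1c(OCOC)cc([C@@H]2CC(=O)c3c(O)c(CC=C)c(O)c(CC=C)c3O2)cc1CC=C | intermediate
18 | (2S)-6,8-diallyl-2-(3-allyl-5-hydroxy-4-methoxyphenyl)-5,7-dihydroxychroman-4-one | COc1c(O)cc([C@@H]2CC(=O)c3c(O)c(CC=C)c(O)c(CC=C)c3O2)cc1CC=C | intermediate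
19 | 2-methyl-2-butene | CC=C(C)C | starting material
20 | isoamoritin, (2S)-5,7-dihydroxy-2-[3-hydroxy-4-methoxy-5-(3-methylbut-2-en-1-yl)phenyl]-6,8-bis(3-methylbut-2-en-1-yl)chroman-4-one | COc1c(O)cc([C@@H]2CC(=O)c3c(O)c(CC=C(C)C)c(O)c(CC=C(C)C)c3O2)cc1CC=C(C)C | target

## Step count and risks

Total: 12 steps. Longest linear sequence: 10 steps (steps 1–6, then 9–12). The ring A branch (steps 7 and 8) joins at step 9.

**Step 10 (key step).** The most likely failure is loss of configuration at C2 through thermal or europium-assisted retro-oxa-Michael opening during the time at 180 °C. Next come an incomplete second shift and cyclisation of a new ortho-allylphenol onto its alkene. The europium chelate is an aid for the first shift only and can be left out. Fallback, from 14 back to the route at 18: the double shift is run before the stereocentre exists. Heating 14 in 1,2-dichlorobenzene should give 6,8-diallyl-5,7-dihydroxy-4H-chromen-4-one F1. NaH and MOMCl in DMF protect both hydroxyls as 6,8-diallyl-5,7-bis(methoxymethoxy)-4H-chromen-4-one F2. Rhodium-catalysed addition of 10 under the conditions of step 9 gives (2S)-6,8-diallyl-2-[3-allyl-4-methoxy-5-(methoxymethoxy)phenyl]-5,7-bis(methoxymethoxy)chroman-4-one F3. HCl in methanol, as in step 11, removes all three acetals and gives 18.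

**Step 9.** A chromone with two donor ethers is a weak acceptor, so slow insertion could let protodeboronation of the electron-rich boronic acid win. The rhodium enolate could expel the aryloxide and open ring C. Traces of rhodium hydride could move the allyl double bonds into conjugation. The facial selectivity could fall short. Fallback, from 8 and 12 back to the route at 15: aryllithium 9, made from 8 as in step 6, is quenched with DMF to give 3-allyl-4-methoxy-5-(methoxymethoxy)benzaldehyde F4. Claisen–Schmidt condensation of F4 with 12 (KOH, EtOH) gives the 2'-hydroxychalcone (E)-1-[2-hydroxy-4,6-bis(allyloxy)phenyl]-3-[3-allyl-4-methoxy-5-(methoxymethoxy)phenyl]prop-2-en-1-one F5. Asymmetric intramolecular oxa-Michael addition under a quinidine- or quinine-derived bifunctional thiourea (whichever series gives the S flavanone) closes ring C to 15, and any shortfall in enantiomeric purity is made up by preparative chromatography on a chiral stationary phase.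

**Step 12.** Exchange may stall at the two ring A allyl groups, which sit beside free hydroxyls that can bind ruthenium. Ruthenium hydride formed in the presence of phenols could move a double bond into conjugation, after which metathesis would shorten the side chain by one carbon. Fallback, from 18 back to the route at 20: TBSCl and imidazole in DMF silylate the two non-chelated hydroxyls to give (2S)-6,8-diallyl-2-[3-allyl-5-(tert-butyldimethylsilyloxy)-4-methoxyphenyl]-7-(tert-butyldimethylsilyloxy)-5-hydroxychroman-4-one F6. Cross-metathesis with 19 as in step 12 gives the triprenyl bis(silyl) ether F7. Et3N·3HF in THF, a non-basic fluoride source, removes both silyl groups to give 20.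

**Step 4.** The MOM acetal may be lost or exchanged at 190 °C, catalysed by the phenol that the rearrangement releases. Fallback, from 3 back to the route at 8: the order is changed so that the rearrangement precedes the acetal. Thermal Claisen rearrangement of 3 gives 3-allyl-5-bromo-2-hydroxybenzaldehyde F8. MeI and K2CO3 give 3-allyl-5-bromo-2-methoxybenzaldehyde F9. Baeyer–Villiger oxidation with mCPBA gives 3-allyl-5-bromo-2-methoxyphenyl formate F10, and K2CO3 in methanol gives 3-allyl-5-bromo-2-methoxyphenol F11. MOMCl and iPr2NEt then give 8. The price is a peracid step in the presence of a C-allyl group.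

## Further compounds

F1 | step 10 | 6,8-diallyl-5,7-dihydroxy-4H-chromen-4-one | O=c1ccoc2c(CC=C)c(O)c(CC=C)c(O)c12
F2 | step 10 | 6,8-diallyl-5,7-bis(methoxymethoxy)-4H-chromen-4-one | O=c1ccoc2c(CC=C)c(OCOC)c(CC=C)c(OCOC)c12
F3 | step 10 | (2S)-6,8-diallyl-2-[3-allyl-4-methoxy-5-(methoxymethoxy)phenyl]-5,7-bis(methoxymethoxy)chroman-4-one | COc1c(OCOC)cc([C@@H]2CC(=O)c3c(OCOC)c(CC=C)c(OCOC)c(CC=C)c3O2)cc1CC=C
F4 | step 9 | 3-allyl-4-methoxy-5-(methoxymethoxy)benzaldehyde | O=Cc1cc(CC=C)c(OC)c(OCOC)c1
F5 | step 9 | (E)-1-[2-hydroxy-4,6-bis(allyloxy)phenyl]-3-[3-allyl-4-methoxy-5-(methoxymethoxy)phenyl]prop-2-en-1-one | COc1c(OCOC)cc(/C=C/C(=O)c2c(O)cc(OCC=C)cc2OCC=C)cc1CC=C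
F6 | step 12 | (2S)-6,8-diallyl-2-[3-allyl-5-(tert-butyldimethylsilyloxy)-4-methoxyphenyl]-7-(tert-butyldimethylsilyloxy)-5-hydroxychroman-4-one | COc1c(O[Si](C)(C)C(C)(C)C)cc([C@@H]2CC(=O)c3c(O)c(CC=C)c(O[Si](C)(C)C(C)(C)C)c(CC=C)c3O2)cc1CC=C
F7 | step 12 | (2S)-2-[3-(tert-butyldimethylsilyloxy)-4-methoxy-5-prenylphenyl]-7-(tert-butyldimethylsilyloxy)-5-hydroxy-6,8-diprenylchroman-4-one | COc1c(O[Si](C)(C)C(C)(C)C)cc([C@@H]2CC(=O)c3c(O)c(CC=C(C)C)c(O[Si](C)(C)C(C)(C)C)c(CC=C(C)C)c3O2)cc1CC=C(C)C
F8 | step 4 | 3-allyl-5-bromo-2-hydroxybenzaldehyde | O=Cc1cc(Br)cc(CC=C)c1O
F9 | step 4 | 3-allyl-5-bromo-2-methoxybenzaldehyde | COc1c(CC=C)cc(Br)cc1C=O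
F10 | step 4 | 3-allyl-5-bromo-2-methoxyphenyl formate | COc1c(CC=C)cc(Br)cc1OC=O
F11 | step 4 | 3-allyl-5-bromo-2-methoxyphenol | COc1c(CC=C)cc(Br)cc1O
A1 | alternative 1 | pentasubstituted ring A phenol from the benzannulation, carrying the bis-silylated 1,3-diol chain to ring B | COc1c(O[Si](C(C)C)(C(C)C)C(C)C)cc([C@H](O[Si](CC)(CC)CC)CC(O[Si](C)(C)C(C)(C)C)c2c(O)c(CC=C(C)C)c(OC(C)(C)C)c(CC=C(C)C)c2O[Si](C(C)C)(C(C)C)C(C)C)cc1CC=C(C)C
A2 | alternative 1 | 3-tert-butoxy-2,4-bis(3-methylbut-2-en-1-yl)cyclobut-2-en-1-one | O=C1C(CC=C(C)C)C(OC(C)(C)C)=C1CC=C(C)C
A3 | alternative 1 | triisopropylsiloxyalkyne carrying the silyl-protected C4–C3–C2 chain and ring B | COc1c(O[Si](C(C)C)(C(C)C)C(C)C)cc([C@H](O[Si](CC)(CC)CC)CC(O[Si](C)(C)C(C)(C)C)C#CO[Si](C(C)C)(C(C)C)C(C)C)cc1CC=C(C)C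
A4 | alternative 2 | (2S)-2,4-cis-4-methoxyflavan tris(methoxymethyl) ether | COc1c(OCOC)cc([C@@H]2C[C@H](OC)c3c(OCOC)c(CC=C(C)C)c(OCOC)c(CC=C(C)C)c3O2)cc1CC=C(C)C
A5 | alternative 2 | 2-(dimethoxymethyl)-3,5-bis(methoxymethoxy)-4,6-bis(3-methylbut-2-en-1-yl)phenol | COC(OC)c1c(O)c(CC=C(C)C)c(OCOC)c(CC=C(C)C)c1OCOC
A6 | alternative 2 | 1-ethenyl-4-methoxy-3-(methoxymethoxy)-5-(3-methylbut-2-en-1-yl)benzene | C=Cc1cc(OCOC)c(OC)c(CC=C(C)C)c1
A7 | alternative 3 | (2S)-isoamoritin tris(triisopropylsilyl) ether | COc1c(O[Si](C(C)C)(C(C)C)C(C)C)cc([C@@H]2CC(=O)c3c(O[Si](C(C)C)(C(C)C)C(C)C)c(CC=C(C)C)c(O[Si](C(C)C)(C(C)C)C(C)C)c(CC=C(C)C)c3O2)cc1CC=C(C)C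
A8 | alternative 3 | ring A aryl diazomethyl ketone bearing the ring B benzyl ether on O1 | [N-]=[N+]=CC(=O)c1c(O[Si](C(C)C)(C(C)C)C(C)C)c(CC=C(C)C)c(O[Si](C(C)C)(C(C)C)C(C)C)c(CC=C(C)C)c1OCc1cc(O[Si](C(C)C)(C(C)C)C(C)C)c(OC)c(CC=C(C)C)c1
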